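**Assumption (one line):** Ar = 3,4,5-trimethoxyphenyl; lignan locants are used in the comments (C7/C8/C9 = THF C2/C3/CH2OH; C8'/C9'/C7' = THF C4/C5/benzylic CH2); the sense of induction in step 3 follows the accepted enamine model for this catalyst and should be confirmed by chiral HPLC of the lactone.

**Retrosynthetic overview**
1. The tetrahydrofuran is closed last, by acid-catalysed dehydrative C7–O ring closure of an acyclic 7-hydroxy triol; C7 falls trans to the C8 substituent.
2. The triol comes from hydride reduction of a trans α-aroyl-β-benzyl-γ-butyrolactone; this temporary lactone ring fixes C8 relative to C8' under thermodynamic control.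
3. The lactone comes from aldehyde reduction and lactonisation of a γ-formyl β-keto ester that already holds all skeletal carbons.
4. Key disconnection C8–C8', between two α-carbonyl carbons (1,4-dicarbonyl): the chiral enamine of 3-arylpropanal is coupled with an α-bromo aroylacetate acting as an electrophilic α-carbonyl (enolonium-type) radical; this sets C8'.
5. Ring order: γ-butyrolactone (formed in step 3, opened in step 4), then tetrahydrofuran (step 5).

**Step 1**
Reactants: 1 5-bromo-1,2,3-trimethoxybenzene; 2 prop-2-en-1-ol (allyl alcohol)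
Product: 3 3-(3,4,5-trimethoxyphenyl)propanal
Conditions: Pd(OAc)2 (3 mol%), Bu4NCl (1 equiv), NaHCO3 (2.5 equiv), DMF, 90 °C
Reagents that add atoms: none
Why: Heck reaction under Jeffery conditions; aryl-palladium adds to the terminal alkene carbon and β-hydride elimination toward the carbinol gives the enol, which tautomerises to the saturated aldehyde (no stereocentre).

**Step 2**
Reactants: 4 ethyl 3-oxo-3-(3,4,5-trimethoxyphenyl)propanoate
Product: 5 ethyl 2-bromo-3-oxo-3-(3,4,5-trimethoxyphenyl)propanoate (racemic)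
Conditions: NBS (1.05 equiv), NH4OAc (10 mol%), Et2O, 25 °C
Reagents that add atoms: N-bromosuccinimide, O=C1CCC(=O)N1Br
Why: Electrophilic α-bromination of the enol of a 1,3-dicarbonyl, much faster than bromination of the acyl-deactivated ring; the new centre is racemic and is destroyed in step 3.

**Step 3**
Reactants: 3 3-(3,4,5-trimethoxyphenyl)propanal; 5 ethyl 2-bromo-3-oxo-3-(3,4,5-trimethoxyphenyl)propanoate
Product: 8 (3S,4R)-3-(3,4,5-trimethoxybenzoyl)-4-[(3,4,5-trimethoxyphenyl)methyl]oxolan-2-one, via γ-formyl β-keto ester 6 (not isolated), via γ-hydroxy β-keto ester 7 (not isolated)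
Conditions: 3 (2 equiv), Ru(bpy)3Cl2 (0.5 mol%), (2R,5S)-2-tert-butyl-3,5-dimethylimidazolidin-4-one·TfOH (20 mol%), 2,6-lutidine (2 equiv), degassed DMF, blue LED, 23 °C; then MeOH, NaBH4, −40 °C; then NaOMe (1.5 equiv), −40 → 20 °C; aq. HCl work-up, chromatography, recrystallise if needed to raise ee
Reagents that add atoms: none
Why: Photoredox/enamine dual-catalytic α-alkylation of an aldehyde with an α-bromo-1,3-dicarbonyl: reduced Ru turns 5 into an electrophilic α-keto-ester radical that adds to the Si face of the E-enamine of 3 (enamine turned away from tert-butyl, Re face blocked by the 5-methyl), setting C8' as R in 6; chemoselective low-temperature NaBH4 reduction of the aldehyde gives 7, whose alkoxide lactonises, and protonation of the α-acyl lactone enolate gives the thermodynamically favoured trans (3S,4R) isomer, setting C8 relative to C8'.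

**Step 4**
Reactants: 8 (3S,4R)-3-(3,4,5-trimethoxybenzoyl)-4-[(3,4,5-trimethoxyphenyl)methyl]oxolan-2-one
Product: 9 (2R,3R)-2-[hydroxy(3,4,5-trimethoxyphenyl)methyl]-3-[(3,4,5-trimethoxyphenyl)methyl]butane-1,4-diol (mixture of carbinol epimers)
Conditions: LiBH4 (4 equiv), THF–MeOH (20:1), 0 °C → rt; aq. NH4Cl
Reagents that add atoms: none
Why: Borohydride reduction of the ketone, then of the lactone to the diol, without touching C8 or C8'; the new carbinol centre (C7) is formed unselectively, which is harmless because step 5 ionises it.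

**Step 5**
Reactants: 9 (2R,3R)-2-[hydroxy(3,4,5-trimethoxyphenyl)methyl]-3-[(3,4,5-trimethoxyphenyl)methyl]butane-1,4-diol
Product: 10 [(2S,3R,4R)-2-(3,4,5-trimethoxyphenyl)-4-[(3,4,5-trimethoxyphenyl)methyl]oxolan-3-yl]methanol
Conditions: (±)-CSA (10 mol%), CH2Cl2 (0.02 M), 0 °C → rt, stop at full conversion with Et3N
Reagents that add atoms: none
Why: Acid-catalysed SN1 dehydrative cycloetherification: both carbinol epimers give the same trimethoxybenzylic cation, only the 9'-OH can trap it in a five-membered ring (the other primary OH would give an oxetane), and the reversible closure places the aryl group trans to the adjacent CH2OH (2S), the all-cis alternative being strongly disfavoured.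

**Compound list**
1 | 5-bromo-1,2,3-trimethoxybenzene | COc1cc(Br)cc(OC)c1OC | starting material
2 | prop-2-en-1-ol (allyl alcohol) | C=CCO | starting material
3 | 3-(3,4,5-trimethoxyphenyl)propanal | COc1cc(CCC=O)cc(OC)c1OC | intermediate
4 | ethyl 3-oxo-3-(3,4,5-trimethoxyphenyl)propanoate | CCOC(=O)CC(=O)c1cc(OC)c(OC)c(OC)c1 | starting material
5 | ethyl 2-bromo-3-oxo-3-(3,4,5-trimethoxyphenyl)propanoate (racemic) | CCOC(=O)C(Br)C(=O)c1cc(OC)c(OC)c(OC)c1 | intermediate
6 | ethyl (3R)-3-formyl-2-(3,4,5-trimethoxybenzoyl)-4-(3,4,5-trimethoxyphenyl)butanoate (C2 epimers; formed in the flask) | O=C[C@H](Cc1cc(OC)c(OC)c(OC)c1)C(C(=O)OCC)C(=O)c1cc(OC)c(OC)c(OC)c1 | intermediate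
7 | ethyl (3R)-3-(hydroxymethyl)-2-(3,4,5-trimethoxybenzoyl)-4-(3,4,5-trimethoxyphenyl)butanoate (C2 epimers; formed in the flask) | OC[C@H](Cc1cc(OC)c(OC)c(OC)c1)C(C(=O)OCC)C(=O)c1cc(OC)c(OC)c(OC)c1 | intermediate
8 | (3S,4R)-3-(3,4,5-trimethoxybenzoyl)-4-[(3,4,5-trimethoxyphenyl)methyl]oxolan-2-one | O=C1OC[C@H](Cc2cc(OC)c(OC)c(OC)c2)[C@H]1C(=O)c1cc(OC)c(OC)c(OC)c1 | intermediate
9 | (2R,3R)-2-[hydroxy(3,4,5-trimethoxyphenyl)methyl]-3-[(3,4,5-trimethoxyphenyl)methyl]butane-1,4-diol (carbinol epimers) | OC[C@H](Cc1cc(OC)c(OC)c(OC)c1)[C@H](CO)C(O)c1cc(OC)c(OC)c(OC)c1 | intermediate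
10 | [(2S,3R,4R)-2-(3,4,5-trimethoxyphenyl)-4-[(3,4,5-trimethoxyphenyl)methyl]oxolan-3-yl]methanol | COc1cc(C[C@H]2CO[C@H](c3cc(OC)c(OC)c(OC)c3)[C@H]2CO)cc(OC)c1OC | target

**Totals**
Total steps: 5. Longest linear sequence: 4 steps (1 → 3 → 8 → 9 → 10, or 4 → 5 → 8 → 9 → 10).

**Three steps most likely to fail**

Step 3 (key coupling). The secondary, hindered bromo keto ester 5 may transfer bromine to the enamine instead of coupling, and 6 is a 1,4-dicarbonyl that can dehydrate to a furan before it is reduced. The fallback sets out from 3 and comes back at 8. Compound 3 is coupled under the same light-driven enamine catalysis with commercial 2-bromo-1-(3,4,5-trimethoxyphenyl)ethan-1-one (COc1cc(C(=O)CBr)cc(OC)c1OC), which gives an unhindered primary phenacyl radical. This yields (2R)-4-oxo-2-[(3,4,5-trimethoxyphenyl)methyl]-4-(3,4,5-trimethoxyphenyl)butanal F1, which is reduced in the same flask with NaBH4 at −78 °C to (3R)-4-hydroxy-3-[(3,4,5-trimethoxyphenyl)methyl]-1-(3,4,5-trimethoxyphenyl)butan-1-one F2. Ethyl chloroformate and pyridine convert the primary alcohol into ethyl (2R)-4-oxo-2-[(3,4,5-trimethoxyphenyl)methyl]-4-(3,4,5-trimethoxyphenyl)butyl carbonate F3. LiHMDS (2.2 equiv, THF, −78 → 0 °C) then closes the lactone by intramolecular C-acylation of the ketone enolate on the carbonate; acidic work-up gives trans keto lactone 8. In this variant C9 arrives as the carbonate carbon instead of with the radical partner.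

Step 5 (ring closure). The benzylic cation can also be attacked by the electron-rich ring of the benzyl group (Friedel–Crafts closure to an aryltetralin), and over-long acid exposure reopens the product.

Step 4 (global reduction). Compound 8 is an enolisable 1,3-dicarbonyl: enolate formation can stall the reduction, and the intermediate aldolate can undergo retro-aldol cleavage. The fallback sets out from 8 and comes back at 9. The one-pot reduction is replaced by a staged route through the isolable aldol-type lactone. Luche reduction (NaBH4, CeCl3·7H2O, MeOH, −40 °C) reduces only the ketone under protic, weakly basic conditions and gives (3S,4R)-3-[hydroxy(3,4,5-trimethoxyphenyl)methyl]-4-[(3,4,5-trimethoxyphenyl)methyl]oxolan-2-one F4. LiAlH4 (THF, 0 °C) then opens this hydroxy lactone to triol 9.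

**Further compounds**
F1 | step 3 | (2R)-4-oxo-2-[(3,4,5-trimethoxyphenyl)methyl]-4-(3,4,5-trimethoxyphenyl)butanal | O=C[C@H](Cc1cc(OC)c(OC)c(OC)c1)CC(=O)c1cc(OC)c(OC)c(OC)c1
F2 | step 3 | (3R)-4-hydroxy-3-[(3,4,5-trimethoxyphenyl)methyl]-1-(3,4,5-trimethoxyphenyl)butan-1-one | OC[C@H](Cc1cc(OC)c(OC)c(OC)c1)CC(=O)c1cc(OC)c(OC)c(OC)c1
F3 | step 3 | ethyl (2R)-4-oxo-2-[(3,4,5-trimethoxyphenyl)methyl]-4-(3,4,5-trimethoxyphenyl)butyl carbonate | CCOC(=O)OC[C@H](Cc1cc(OC)c(OC)c(OC)c1)CC(=O)c1cc(OC)c(OC)c(OC)c1
F4 | step 4 | (3S,4R)-3-[hydroxy(3,4,5-trimethoxyphenyl)methyl]-4-[(3,4,5-trimethoxyphenyl)methyl]oxolan-2-one (carbinol epimers) | O=C1OC[C@H](Cc2cc(OC)c(OC)c(OC)c2)[C@H]1C(O)c1cc(OC)c(OC)c(OC)c1
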